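**Strategy.** The carbocycle of the chromene core (C5, C6, C7, C8, C8a, C4a) carries oxygen on C5, C7 and C8a, so it is a masked phloroglucinol. It is made by a Danheiser-type ketene–alkyne benzannulation: a vinylketene (C5 as ketene carbon, C8 as its α-carbon, the C8a=C4a enol-ether double bond of a preformed cis-2,3-dimethyl-dihydropyranone as the vinyl unit), released from a pyranonylacetyl chloride, meets a siloxyalkyne (C6≡C7–OSi) carrying the pinene-derived cyclobutylmethyl group. One [2+2] cycloaddition forms C5–C6 and C7–C8; 4π opening and 6π closure then deliver the aromatic chromanone. Asymmetric Friedel–Crafts introduction of the side chain and a late, catalyst-controlled dearomative C6 prenylation finish the synthesis.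

Key step: step 9

Remark: the Trost ligand in step 12 is used as the enantiomer that delivers the prenyl group to the C6 face that gives the (6R) centre.

Step 1
Reactants: 1 (1S,5S)-(−)-α-pinene
Product: 2 2-[(1R,3R)-3-acetyl-2,2-dimethylcyclobutyl]acetic acid (cis-pinonic acid)
Conditions: RuCl3·xH2O (2 mol %), NaIO4 (4.1 equiv), EtOAc/MeCN/H2O, 0 °C → rt
Reagents that add atoms: sodium periodate, [Na+].[O-]I(=O)(=O)=O
Why: RuO4 generated in situ cleaves the trisubstituted ring alkene to methyl ketone and carboxylic acid (Sharpless oxidative cleavage), and the two cis cyclobutane stereocentres are carried over unchanged from the pinene bridgeheads.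

Step 2
Reactants: 2 cis-pinonic acid
Product: 3 methyl 2-[(1R,3R)-3-acetyl-2,2-dimethylcyclobutyl]acetate
Conditions: TMSCHN2 (1.2 equiv), toluene/MeOH 4:1, 0 °C
Reagents that add atoms: trimethylsilyldiazomethane, C[Si](C)(C)C=[N+]=[N-]
Why: O-methylation of the acid by diazomethane released from TMSCHN2/MeOH is neutral, so the epimerisable carbon next to the acetyl group should stay cis.

Step 3
Reactants: 3 methyl cis-pinonate
Product: 4 methyl 2-[(1R,3S)-2,2-dimethyl-3-(prop-1-en-2-yl)cyclobutyl]acetate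
Conditions: Ph3PCH3Br (1.3 equiv), KOtBu (1.25 equiv), THF, 0 °C; then 3, 0 °C → rt
Reagents that add atoms: methyltriphenylphosphonium bromide, C[P+](c1ccccc1)(c1ccccc1)c1ccccc1.[Br-]
Why: Wittig methylenation converts the methyl ketone into the isopropenyl group while the ester is untouched; the ylide is kept free of excess alkoxide to avoid cis-to-trans epimerisation.

Step 4
Reactants: 4 methyl 2-[(1R,3S)-2,2-dimethyl-3-(prop-1-en-2-yl)cyclobutyl]acetate
Product: 6 triisopropyl({3-[(1R,3S)-2,2-dimethyl-3-(prop-1-en-2-yl)cyclobutyl]prop-1-yn-1-yl}oxy)silane, via lithium ynolate 5 (not isolated)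
Conditions: CH2Br2, LiTMP, THF, −78 °C; LiHMDS; n-BuLi, −78 → 0 °C; then TIPSCl, −78 °C → rt
Reagents that add atoms: dibromomethane, BrCBr; chlorotriisopropylsilane, CC(C)[Si](Cl)(C(C)C)C(C)C
Why: Kowalski ester homologation, in which LiCHBr2 adds to the ester, bromine–lithium exchange on the dibromo enolate triggers a 1,2-shift to the ynolate, and the bulky silyl chloride traps it on oxygen to give the siloxyalkyne.

Step 5
Reactants: 7 (S)-4-benzyl-3-propionyloxazolidin-2-one, 8 acetaldehyde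
Product: 9 (S)-4-benzyl-3-[(2S,3R)-3-hydroxy-2-methylbutanoyl]oxazolidin-2-one
Conditions: Bu2BOTf (1.1 equiv), iPr2NEt (1.2 equiv), CH2Cl2, 0 °C; MeCHO, −78 → 0 °C; then pH 7 buffer, MeOH, H2O2
Reagents that add atoms: none
Why: Evans syn aldol through the Z boron enolate and a Zimmerman–Traxler chair, in which the (S)-benzyl auxiliary sets the (2S,3R) syn pair that later becomes the cis-2,3-dimethyl unit.

Step 6
Reactants: 9 aldol adduct
Product: 10 (2S,3R)-3-hydroxy-N-methoxy-N,2-dimethylbutanamide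
Conditions: MeNH(OMe)·HCl, AlMe3, CH2Cl2, 0 °C → rt; aq. potassium sodium tartrate
Reagents that add atoms: N,O-dimethylhydroxylamine hydrochloride, CNOC.Cl
Why: Aluminium amide transamidation of the imide (Weinreb amide formation) releases the auxiliary without touching either stereocentre.

Step 7
Reactants: 10 Weinreb amide, 11 tert-butyl acetoacetate
Product: 12 tert-butyl (6S,7R)-7-hydroxy-6-methyl-3,5-dioxooctanoate
Conditions: 11 (3.5 equiv), LDA (7 equiv), THF, 0 °C; then 10, −78 → 0 °C; aq. NH4Cl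
Reagents that add atoms: none
Why: The Weiler dianion of the acetoacetate attacks the Weinreb amide through its γ-carbon (Claisen-type acylation held at the ketone stage by the chelated tetrahedral intermediate), with the excess dianion absorbing the free hydroxyl proton.

Step 8
Reactants: 12 tert-butyl (6S,7R)-7-hydroxy-6-methyl-3,5-dioxooctanoate
Product: 13 2-[(2R,3S)-2,3-dimethyl-4-oxo-3,4-dihydro-2H-pyran-6-yl]acetic acid
Conditions: TFA/CH2Cl2 1:4, 0 °C → rt, 2 h
Reagents that add atoms: none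
Why: Acid-mediated cyclodehydration of the δ-hydroxy-β-diketone (hemiketal at C3, then loss of water; only the six-membered mode is possible) precedes cleavage of the tert-butyl ester, so the syn pair becomes the cis-2,3-dimethyl-dihydropyranone before a free β-keto acid can decarboxylate.

Step 9
Reactants: 13 2-[(2R,3S)-2,3-dimethyl-4-oxo-3,4-dihydro-2H-pyran-6-yl]acetic acid, 6 triisopropyl({3-[(1R,3S)-2,2-dimethyl-3-(prop-1-en-2-yl)cyclobutyl]prop-1-yn-1-yl}oxy)silane
Product: 18 (2R,3S)-6-{[(1R,3S)-2,2-dimethyl-3-(prop-1-en-2-yl)cyclobutyl]methyl}-5,7-dihydroxy-2,3-dimethylchroman-4-one, via acid chloride 14 (not isolated), via vinylketene 15 (not isolated), via 4-pyranonylcyclobutenone 16 (not isolated), via silyl ether 17 (not isolated)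
Conditions: (COCl)2, DMF (cat.), CH2Cl2, 0 °C, concentrate; slow addition to 6 (1.5 equiv), Et3N (1.3 equiv), toluene, 0 °C → rt; filter, 80 °C, 3 h; then TBAF, AcOH, THF, 0 °C
Reagents that add atoms: none
Why: Triethylamine dehydrochlorinates 14 to vinylketene 15, which adds the siloxyalkyne in a regioselective thermal [2+2] cycloaddition (ketene carbonyl carbon to the alkyl-bearing alkyne carbon, ketene α-carbon to the silyloxy carbon), so that the C5–C6 and C7–C8 bonds of the chromanone arise together in cyclobutenone 16. Heating opens the four-membered ring by 4π conrotatory electrocyclic cleavage of the former ketene C–C bond (strain release) to a dienylketene, and the carbocycle closes by 6π disrotatory electrocyclisation of the ketene carbon onto C-5 of the dihydropyranone (the C5–C4a bond), followed by tautomerisation to the phenol. The closest known reaction is the Danheiser benzannulation of vinylketenes with siloxyalkynes (Smith–Hoehn type). No stereocentre is formed, and the cis-2,3-dimethyl pair from step 5 should not be enolised under these weakly basic conditions. The selectivity required is the orientation of the [2+2], secured by the polarisation of the ynol ether, and cycloaddition faster than ketene dimerisation, secured by slow addition of 14 to excess 6. Buffered fluoride finally cleaves the silyl ether of 17.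

Step 10
Reactants: 18 (2R,3S)-6-{[(1R,3S)-2,2-dimethyl-3-(prop-1-en-2-yl)cyclobutyl]methyl}-5,7-dihydroxy-2,3-dimethylchroman-4-one, 19 (E)-cinnamaldehyde
Product: 20 (2R,3S,10S)-6-{[(1R,3S)-2,2-dimethyl-3-(prop-1-en-2-yl)cyclobutyl]methyl}-5,8-dihydroxy-2,3-dimethyl-10-phenyl-2,3,9,10-tetrahydro-4H,8H-pyrano[2,3-f]chromen-4-one (lactol, both C8 anomers)
Conditions: (S)-α,α-diphenylprolinol trimethylsilyl ether (20 mol %), PhCO2H (20 mol %), toluene, 0 °C → rt
Reagents that add atoms: none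
Why: Iminium activation of the enal lets C8, the only free ring carbon of the phloroglucinol, add to the unshielded Si face of the β-carbon (organocatalytic Friedel–Crafts alkylation/hemiacetalisation), which sets the benzylic (S) centre under catalyst control while the 7-OH closes the lactol.

Step 11
Reactants: 20 lactol
Product: 21 (2R,3S,10S)-6-{[(1R,3S)-2,2-dimethyl-3-(prop-1-en-2-yl)cyclobutyl]methyl}-5-hydroxy-2,3-dimethyl-10-phenyl-2,3,9,10-tetrahydro-4H,8H-pyrano[2,3-f]chromene-4,8-dione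
Conditions: Ag2CO3 on Celite (4 equiv), toluene, 80 °C
Reagents that add atoms: none
Why: Fétizon oxidation takes the lactol to the lactone under neutral conditions that spare the hydrogen-bonded phenol, the isopropenyl group and the epimerisable C3 centre, and removes the aldehyde oxidation level before any basic step so that retro-Michael loss of the side chain is excluded.

Step 12
Reactants: 21 lactone
Product: 23 (3S)-3-[(2R,3S,6R)-6-{[(1R,3S)-2,2-dimethyl-3-(prop-1-en-2-yl)cyclobutyl]methyl}-4-hydroxy-2,3-dimethyl-6-(3-methylbut-2-en-1-yl)-5,7-dioxo-3,5,6,7-tetrahydro-2H-chromen-8-yl]-3-phenylpropanoic acid (CNP0328119.1), via tripotassium phenoxide carboxylate 22 (not isolated)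
Conditions: KOSiMe3 (3.2 equiv), THF, 0 °C → rt; then Pd2(dba)3·CHCl3 (2.5 mol %), DACH-phenyl Trost ligand (7.5 mol %, enantiomer selected for 6R), prenyl acetate (1.1 equiv), −20 → 0 °C; pH 4 phosphate buffer
Reagents that add atoms: potassium trimethylsilanolate, C[Si](C)(C)[O-].[K+]; prenyl acetate, CC(=O)OCC=C(C)C
Why: Silanolate opens the aryl lactone to the carboxylate and frees the 7-oxide, and the phloroglucinolate then attacks the π-prenyl palladium complex at its unsubstituted terminus through C6 (dearomative Tsuji–Trost asymmetric allylic alkylation), with the chiral ligand pocket choosing the C6 face, the branched substituent shielding C8, and reversible O-allylation under palladium funnelling material to the C-prenyl dione.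

**Compound list**
1 | (1S,5S)-(−)-α-pinene | CC1=CC[C@H]2C[C@@H]1C2(C)C | starting material
2 | 2-[(1R,3R)-3-acetyl-2,2-dimethylcyclobutyl]acetic acid | CC(=O)[C@@H]1C[C@H](CC(=O)O)C1(C)C | intermediate
3 | methyl 2-[(1R,3R)-3-acetyl-2,2-dimethylcyclobutyl]acetate | CC(=O)[C@@H]1C[C@H](CC(=O)OC)C1(C)C | intermediate
4 | methyl 2-[(1R,3S)-2,2-dimethyl-3-(prop-1-en-2-yl)cyclobutyl]acetate | C=C(C)[C@@H]1C[C@H](CC(=O)OC)C1(C)C | intermediate
5 | lithium 3-[(1R,3S)-2,2-dimethyl-3-(prop-1-en-2-yl)cyclobutyl]prop-1-yn-1-olate | C=C(C)[C@@H]1C[C@H](CC#C[O-])C1(C)C.[Li+] | intermediate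
6 | triisopropyl({3-[(1R,3S)-2,2-dimethyl-3-(prop-1-en-2-yl)cyclobutyl]prop-1-yn-1-yl}oxy)silane | C=C(C)[C@@H]1C[C@H](CC#CO[Si](C(C)C)(C(C)C)C(C)C)C1(C)C | intermediate
7 | (S)-4-benzyl-3-propionyloxazolidin-2-one | CCC(=O)N1[C@@H](Cc2ccccc2)COC1=O | starting material
8 | acetaldehyde | CC=O | starting material
9 | (S)-4-benzyl-3-[(2S,3R)-3-hydroxy-2-methylbutanoyl]oxazolidin-2-one | O=C1OC[C@H](Cc2ccccc2)N1C(=O)[C@@H](C)[C@@H](C)O | intermediate
10 | (2S,3R)-3-hydroxy-N-methoxy-N,2-dimethylbutanamide | CON(C)C(=O)[C@@H](C)[C@@H](C)O | intermediate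
11 | tert-butyl acetoacetate | CC(=O)CC(=O)OC(C)(C)C | starting material
12 | tert-butyl (6S,7R)-7-hydroxy-6-methyl-3,5-dioxooctanoate | CC(C)(C)OC(=O)CC(=O)CC(=O)[C@@H](C)[C@@H](C)O | intermediate
13 | 2-[(2R,3S)-2,3-dimethyl-4-oxo-3,4-dihydro-2H-pyran-6-yl]acetic acid | OC(=O)CC1=CC(=O)[C@@H](C)[C@@H](C)O1 | intermediate
14 | 2-[(2R,3S)-2,3-dimethyl-4-oxo-3,4-dihydro-2H-pyran-6-yl]acetyl chloride | ClC(=O)CC1=CC(=O)[C@@H](C)[C@@H](C)O1 | intermediate
15 | (2R,3S)-2,3-dimethyl-6-(2-oxoethenyl)-2,3-dihydro-4H-pyran-4-one (vinylketene) | O=C=CC1=CC(=O)[C@@H](C)[C@@H](C)O1 | intermediate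
16 | 2-{[(1R,3S)-2,2-dimethyl-3-(prop-1-en-2-yl)cyclobutyl]methyl}-4-[(2R,3S)-2,3-dimethyl-4-oxo-3,4-dihydro-2H-pyran-6-yl]-3-[(triisopropylsilyl)oxy]cyclobut-2-en-1-one (C4 epimers) | O=C1C(C[C@H]2C[C@@H](C(C)=C)C2(C)C)=C(O[Si](C(C)C)(C(C)C)C(C)C)C1C1=CC(=O)[C@@H](C)[C@@H](C)O1 | intermediate
17 | (2R,3S)-6-{[(1R,3S)-2,2-dimethyl-3-(prop-1-en-2-yl)cyclobutyl]methyl}-5-hydroxy-2,3-dimethyl-7-[(triisopropylsilyl)oxy]chroman-4-one | CC(C)[Si](Oc1cc2O[C@H](C)[C@H](C)C(=O)c2c(O)c1C[C@H]1C[C@@H](C(C)=C)C1(C)C)(C(C)C)C(C)C | intermediate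
18 | (2R,3S)-6-{[(1R,3S)-2,2-dimethyl-3-(prop-1-en-2-yl)cyclobutyl]methyl}-5,7-dihydroxy-2,3-dimethylchroman-4-one | Oc1cc2O[C@H](C)[C@H](C)C(=O)c2c(O)c1C[C@H]1C[C@@H](C(C)=C)C1(C)C | intermediate
19 | (E)-cinnamaldehyde | O=C/C=C/c1ccccc1 | starting material
20 | (2R,3S,10S)-6-{[(1R,3S)-2,2-dimethyl-3-(prop-1-en-2-yl)cyclobutyl]methyl}-5,8-dihydroxy-2,3-dimethyl-10-phenyl-2,3,9,10-tetrahydro-4H,8H-pyrano[2,3-f]chromen-4-one | OC1C[C@@H](c2ccccc2)c2c(O1)c(C[C@H]3C[C@@H](C(C)=C)C3(C)C)c(O)c3c2O[C@H](C)[C@H](C)C3=O | intermediate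
21 | (2R,3S,10S)-6-{[(1R,3S)-2,2-dimethyl-3-(prop-1-en-2-yl)cyclobutyl]methyl}-5-hydroxy-2,3-dimethyl-10-phenyl-2,3,9,10-tetrahydro-4H,8H-pyrano[2,3-f]chromene-4,8-dione | O=C1C[C@@H](c2ccccc2)c2c(O1)c(C[C@H]3C[C@@H](C(C)=C)C3(C)C)c(O)c3c2O[C@H](C)[C@H](C)C3=O | intermediate
22 | tripotassium (3S)-3-[(2R,3S)-6-{[(1R,3S)-2,2-dimethyl-3-(prop-1-en-2-yl)cyclobutyl]methyl}-2,3-dimethyl-5,7-dioxido-4-oxochroman-8-yl]-3-phenylpropanoate | [K+].[K+].[K+].[O-]C(=O)C[C@@H](c1ccccc1)c1c([O-])c(C[C@H]2C[C@@H](C(C)=C)C2(C)C)c([O-])c2c1O[C@H](C)[C@H](C)C2=O | intermediate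
23 | (3S)-3-[(2R,3S,6R)-6-{[(1R,3S)-2,2-dimethyl-3-(prop-1-en-2-yl)cyclobutyl]methyl}-4-hydroxy-2,3-dimethyl-6-(3-methylbut-2-en-1-yl)-5,7-dioxo-3,5,6,7-tetrahydro-2H-chromen-8-yl]-3-phenylpropanoic acid (CNP0328119.1) | C=C(C)[C@@H]1C[C@H](C[C@@]2(CC=C(C)C)C(=O)C3=C(O)[C@@H](C)[C@@H](C)OC3=C([C@@H](CC(=O)O)c3ccccc3)C2=O)C1(C)C | target

**Total step count:** 12. **Longest linear sequence:** 8 steps (steps 1–4, 9–12; equally steps 5–8, 9–12).

**Steps most likely to fail**

Step 9. The vinylketene may dimerise or be oligomerised by the amine before it meets the alkyne, the siloxyalkyne may be protodesilylated by the ammonium salt, and the cascade may stall at the cyclobutenone. The fallback generates the same vinylketene without any base, by photochemical Wolff rearrangement (second-generation Danheiser protocol). It sets out from 10 and comes back to the route at 18. Addition of MeMgBr to 10 should give (3S,4R)-4-hydroxy-3-methylpentan-2-one F1. Kinetic enolisation of the methyl group (LiHMDS, 2.2 equiv, THF, −78 °C) and Claisen condensation with diethyl oxalate should give ethyl (5S,6R)-6-hydroxy-5-methyl-2,4-dioxoheptanoate F2, which TFA cyclodehydrates to ethyl (2R,3S)-2,3-dimethyl-4-oxo-3,4-dihydro-2H-pyran-6-carboxylate F3. Mild ester cleavage (Me3SnOH, 1,2-dichloroethane, 60 °C) should give (2R,3S)-2,3-dimethyl-4-oxo-3,4-dihydro-2H-pyran-6-carboxylic acid F4, and oxalyl chloride followed by CH2N2 should give (2R,3S)-6-(2-diazoacetyl)-2,3-dimethyl-2,3-dihydro-4H-pyran-4-one F5. Irradiation of F5 with 6 (300–350 nm, CH2Cl2, rt) and then heating to 80 °C in toluene should give 17 through 15 and 16, and buffered TBAF returns 18.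

Step 12. The chiral catalyst may give poor facial selectivity at C6 on this large substrate, prenylation may end on oxygen or at C8, and the lactone may not open cleanly in the same pot. The fallback separates the events and uses ion-pair control instead of palladium. It sets out from 21 and comes back at 23. NaOMe in MeOH at 0 °C should open the lactone to methyl (3S)-3-[(2R,3S)-6-{[(1R,3S)-2,2-dimethyl-3-(prop-1-en-2-yl)cyclobutyl]methyl}-5,7-dihydroxy-2,3-dimethyl-4-oxochroman-8-yl]-3-phenylpropanoate F6. Alkylative dearomatisation with prenyl bromide under chiral phase-transfer catalysis (O-allyl-N-(9-anthracenylmethyl)cinchonidinium bromide, CsOH·H2O, toluene, −40 °C) should give methyl (3S)-3-[(2R,3S,6R)-6-{[(1R,3S)-2,2-dimethyl-3-(prop-1-en-2-yl)cyclobutyl]methyl}-4-hydroxy-2,3-dimethyl-6-(3-methylbut-2-en-1-yl)-5,7-dioxo-3,5,6,7-tetrahydro-2H-chromen-8-yl]-3-phenylpropanoate F7, with the minor C6 epimer removed by preparative HPLC if needed. LiOH in THF/H2O then gives 23.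

Step 10. The acyl-deactivated phloroglucinol may react sluggishly with the iminium ion, reversible addition may erode the enantiomeric purity, and the lactol may dehydrate. The fallback builds a coumarin and sets the benzylic centre by asymmetric conjugate reduction. It sets out from 18 and comes back at 21, replacing steps 10 and 11. Selective acylation of the 7-OH with phenylpropiolic acid (DCC, DMAP cat., CH2Cl2) should give (2R,3S)-6-{[(1R,3S)-2,2-dimethyl-3-(prop-1-en-2-yl)cyclobutyl]methyl}-5-hydroxy-2,3-dimethyl-4-oxochroman-7-yl 3-phenylprop-2-ynoate F8. Intramolecular hydroarylation at C8 (PtCl4, or AuCl3/AgOTf, 1,2-dichloroethane, rt) should give (2R,3S)-6-{[(1R,3S)-2,2-dimethyl-3-(prop-1-en-2-yl)cyclobutyl]methyl}-5-hydroxy-2,3-dimethyl-10-phenyl-2,3-dihydro-4H,8H-pyrano[2,3-f]chromene-4,8-dione F9. Copper hydride conjugate reduction (Cu(OAc)2·H2O, (S)-DTBM-SEGPHOS or its antipode as required for 10S, diethoxymethylsilane, t-BuOH, toluene) should reduce only the coumarin double bond and give 21.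

**Further compounds**
F1 | step 9 | (3S,4R)-4-hydroxy-3-methylpentan-2-one | CC(=O)[C@@H](C)[C@@H](C)O
F2 | step 9 | ethyl (5S,6R)-6-hydroxy-5-methyl-2,4-dioxoheptanoate | CCOC(=O)C(=O)CC(=O)[C@@H](C)[C@@H](C)O
F3 | step 9 | ethyl (2R,3S)-2,3-dimethyl-4-oxo-3,4-dihydro-2H-pyran-6-carboxylate | CCOC(=O)C1=CC(=O)[C@@H](C)[C@@H](C)O1
F4 | step 9 | (2R,3S)-2,3-dimethyl-4-oxo-3,4-dihydro-2H-pyran-6-carboxylic acid | OC(=O)C1=CC(=O)[C@@H](C)[C@@H](C)O1
F5 | step 9 | (2R,3S)-6-(2-diazoacetyl)-2,3-dimethyl-2,3-dihydro-4H-pyran-4-one | [N-]=[N+]=CC(=O)C1=CC(=O)[C@@H](C)[C@@H](C)O1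
F6 | step 12 | methyl (3S)-3-[(2R,3S)-6-{[(1R,3S)-2,2-dimethyl-3-(prop-1-en-2-yl)cyclobutyl]methyl}-5,7-dihydroxy-2,3-dimethyl-4-oxochroman-8-yl]-3-phenylpropanoate | COC(=O)C[C@@H](c1ccccc1)c1c(O)c(C[C@H]2C[C@@H](C(C)=C)C2(C)C)c(O)c2c1O[C@H](C)[C@H](C)C2=O
F7 | step 12 | methyl (3S)-3-[(2R,3S,6R)-6-{[(1R,3S)-2,2-dimethyl-3-(prop-1-en-2-yl)cyclobutyl]methyl}-4-hydroxy-2,3-dimethyl-6-(3-methylbut-2-en-1-yl)-5,7-dioxo-3,5,6,7-tetrahydro-2H-chromen-8-yl]-3-phenylpropanoate | C=C(C)[C@@H]1C[C@H](C[C@@]2(CC=C(C)C)C(=O)C3=C(O)[C@@H](C)[C@@H](C)OC3=C([C@@H](CC(=O)OC)c3ccccc3)C2=O)C1(C)C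
F8 | step 10 | (2R,3S)-6-{[(1R,3S)-2,2-dimethyl-3-(prop-1-en-2-yl)cyclobutyl]methyl}-5-hydroxy-2,3-dimethyl-4-oxochroman-7-yl 3-phenylprop-2-ynoate | O=C(C#Cc1ccccc1)Oc1cc2O[C@H](C)[C@H](C)C(=O)c2c(O)c1C[C@H]1C[C@@H](C(C)=C)C1(C)C
F9 | step 10 | (2R,3S)-6-{[(1R,3S)-2,2-dimethyl-3-(prop-1-en-2-yl)cyclobutyl]methyl}-5-hydroxy-2,3-dimethyl-10-phenyl-2,3-dihydro-4H,8H-pyrano[2,3-f]chromene-4,8-dione | O=C1C=C(c2ccccc2)c2c(O1)c(C[C@H]3C[C@@H](C(C)=C)C3(C)C)c(O)c3c2O[C@H](C)[C@H](C)C3=O
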